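The rate constants are those of an exercise; the rest is arithmetic.

Late in Thursday's and Saturday's runs we want to know what each flask holds, and both stop at the same time, so the clock will not tell them apart.

    starting complex + incoming ligand → leaving ligand + complex with one exchanged (k1 = 0.089 /M/s)
    complex with one exchanged + incoming ligand → leaving ligand + complex with two exchanged (k2 = 0.035 /M/s)
    complex with two exchanged + incoming ligand → leaving ligand + complex with three exchanged (k3 = 0.038 /M/s)
    2 incoming ligand → self-condensation product (k4 = 0.068 /M/s)

all flasks: starting complex 0.30 M; leaving ligand 1.50 M; time 40 s
- Thursday's: incoming ligand 0.330 M
- Saturday's: incoming ligand 0.830 M

- which of these there is most of at the end, counted by the starting complex in it, Thursday's (complex with two exchanged / complex with three exchanged / complex with one exchanged / starting complex)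
- which of these there is most of at the end, counted by the starting complex in it, Saturday's (complex with two exchanged / complex with three exchanged / complex with one exchanged / starting complex)
- final amount of the leader among these, as a percentage of the starting complex charged, in Thursday's
- final amount of the leader among these, as a percentage of the starting complex charged, in Saturday's

Each step on a complex runs in proportion to the incoming ligand, so we measure progress by the exposure E, the area under the ligand concentration plotted against time. On this scale the steps are pseudo-first-order, and the starting complex left falls exponentially in E with the first constant. Solving the first two steps in E gives the crossing exposure 8.78 M·s, where the complex with one exchanged equals the starting complex; it comes from the first two constants, with no charge in it.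

By the self-condensation step taken by itself, the ligand's first half-life is 22.3 s on Thursday's and 8.86 s on Saturday's, both shorter than the 40 s run, so we do not take the ligand as staying at its charge. We solve two extreme flasks instead. If the complexes took no ligand, E would be 7.56 M·s on Thursday's and 12.6 M·s on Saturday's. If the whole charge of complex kept taking ligand at the first step's pace, E would be 5.47 M·s on Thursday's and 9.77 M·s on Saturday's. Each real flask lies between its two values, since the later steps are slower than the first. Thursday's band lies below the crossing, so we commit to starting complex, at 51.0% to 61.5%. Saturday's lies above it, so we commit to complex with one exchanged, at 48.0% to 52.3%.

The forecast, holding that “the useful measure is the time-integrated ligand exposure”, gave starting complex at 60% (56% to 64%) for Thursday's and complex with one exchanged at 49% (46% to 52%) for Saturday's.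

Thursday's ends with starting complex at 60.4%, and Saturday's with complex with one exchanged at 49.0%. The starting complex left reads as exposures of 5.67 M·s on Thursday's and 10.3 M·s on Saturday's, one on each side of the crossing. A neighbour of Saturday's charged with 0.075 M of starting complex has its lower edge at 11.8 M·s, also above the crossing, so complex with one exchanged should lead there, with 32.7% to 35.1% of starting complex left. That flask ends with 34.5% of starting complex and 51.6% of complex with one exchanged.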